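## Retrosynthetic overview
1. The target comes from C8 isobutyrylation of the C6 α‑hydroxy‑1,3‑dione. That dione comes from C6 prenylation and hydroxylation of the cyclooctane‑1,3‑dione **14**.
2. The only ring, the eight‑membered carbocycle, is closed by an intramolecular Claisen between C5 (ester) and C6 (methyl ketone) of keto‑ester **13**.
3. **13** comes from Wacker oxidation of a propenyl group and C4 prenylation of **10**.
4. **10** comes from a photoredox decarboxylative Giese reaction (C2–C3 bond) of acid **8** with methyl acrylate.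
5. **8** comes from an Ireland–Claisen of ester **7**, which forms the quaternary C1 and transfers chirality from (R)‑but‑3‑en‑2‑ol. **7** is built from diene **3**, the butenol and acid **6**.

**Labels:** C1–C8 are the target's ring carbons in SMILES order. C1 is the quaternary C(Me)(homoprenyl). C2 and C4 are CH(prenyl). C3 is CH2. C5 and C7 are C=O. C6 is C(OH)(prenyl). C8 is CH–C(O)iPr.

**Assumptions**
- C4 and C8 are α to ketones and equilibrate under the basic steps. I assume they settle at the natural configuration (4S, 8R).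
- I assume that 1,2‑induction from C1 in step 5 and the ring's facial bias in step 10 give the natural C2 and C6 configurations.

## Route

**Step 1**
Reactants: **1** 6‑methylhept‑5‑en‑2‑one (sulcatone); **2** methyltriphenylphosphonium bromide
Product: **3** 2,6‑dimethylhepta‑1,5‑diene
Conditions: KOtBu, THF, 0 °C → rt
Reagents that add atoms: methylenetriphenylphosphorane (from **2**), C=P(c1ccccc1)(c1ccccc1)c1ccccc1, delivers =CH2
Why: Wittig methylenation converts the methyl ketone into the 1,1‑disubstituted alkene needed for cross‑metathesis.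

**Step 2**
Reactants: **3** (3 equiv); **4** (R)‑but‑3‑en‑2‑ol
Product: **5** (2R,3E)‑4,8‑dimethylnona‑3,7‑dien‑2‑ol
Conditions: Hoveyda–Grubbs II (5 mol %), CH2Cl2, 40 °C
Reagents that add atoms: none
Why: Cross‑metathesis forms the E‑trisubstituted allylic alcohol, and the carbinol stereocentre of **4** is the only chirality input.

**Step 3**
Reactants: **5**; **6** 5‑methylhex‑4‑enoic acid
Product: **7** (2R,3E)‑4,8‑dimethylnona‑3,7‑dien‑2‑yl 5‑methylhex‑4‑enoate
Conditions: EDC·HCl, DMAP, CH2Cl2, 0 °C → rt
Reagents that add atoms: none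
Why: Steglich esterification proceeds without touching the stereocentre.

**Step 4**
Reactant: **7**
Product: **8** (2S,3S,4E)‑3‑methyl‑2‑(3‑methylbut‑2‑enyl)‑3‑(4‑methylpent‑3‑enyl)hex‑4‑enoic acid
Conditions: LDA, THF, –78 °C; TBSCl; –78 °C → rt, then 60 °C; then 1 M HCl
Reagents that add atoms: none (the TBS group is lost on work‑up)
Why: In the Ireland–Claisen, a chair transition state with the carbinol methyl equatorial and the E‑alkene sets the quaternary C1 with the target's spatial arrangement (R in the target's CIP labelling), so the butenol's chirality is transferred to C1.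

**Step 5**
Reactants: **8**; **9** methyl acrylate (5 equiv)
Product: **10** methyl (4R,5R,6E)‑5‑methyl‑4‑(3‑methylbut‑2‑enyl)‑5‑(4‑methylpent‑3‑enyl)oct‑6‑enoate
Conditions: Mes‑Acr‑Me⁺ BF4⁻ (2.5 mol %), PhSSPh (10 mol %), iPr2NEt (20 mol %), MeCN/PhCF3, blue LEDs (450 nm), 25 °C
Reagents that add atoms: methyl acrylate, C=CC(=O)OC, adds CH2CH2CO2Me
Why: Photoredox decarboxylative Giese reaction (Nicewicz‑type) joins C2 to C3 through the planar C2 radical, which adds anti to the quaternary C1 (1,2‑induction); trisubstituted alkenes are inert to the nucleophilic radical.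

**Step 6**
Reactant: **10**
Product: **12** methyl (4S,5R,6E)‑5‑methyl‑2,4‑bis(3‑methylbut‑2‑enyl)‑5‑(4‑methylpent‑3‑enyl)oct‑6‑enoate (C2′ epimers ~1:1)
Conditions: LDA, THF, –78 °C; **11** prenyl bromide; –78 → 0 °C
Reagents that add atoms: prenyl bromide (**11**), CC(C)=CCBr
Why: Ester‑enolate α‑alkylation installs the C4 prenyl, and the C4 epimers converge later because C4 is α to a ketone.

**Step 7**
Reactant: **12**
Product: **13** methyl (4S,5S)‑5‑methyl‑7‑oxo‑2,4‑bis(3‑methylbut‑2‑enyl)‑5‑(4‑methylpent‑3‑enyl)octanoate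
Conditions: PdCl2 (10 mol %), CuCl, O2 (1 atm), DMF/H2O 7:1, 60 °C
Reagents that add atoms: water, O (supplies the carbonyl oxygen)
Why: Wacker–Tsuji oxidation of the 1,2‑disubstituted propenyl group puts the ketone at C7, remote from the quaternary centre, and leaves the trisubstituted alkenes untouched.

**Step 8**
Reactant: **13**
Product: **14** (4S,6S,7S)‑7‑methyl‑7‑(4‑methylpent‑3‑enyl)‑4,6‑bis(3‑methylbut‑2‑enyl)cyclooctane‑1,3‑dione
Conditions: LiHMDS (2.5 equiv), THF, –78 °C, added by syringe pump to a 3 mM solution; MgBr2·OEt2 (1.2 equiv); warm to 0 °C; aq. NH4Cl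
Reagents that add atoms: none
Why: Proposed new method: irreversible kinetic enolization of the unhindered C6 methyl (C8 is neopentylic) gives a Mg‑chelated keto‑ester that cyclizes through the C6 enolate, and the acidic eight‑membered 1,3‑diketone (as its anion) is the thermodynamic sink; closest known reactions are Dieckmann and Weiler intramolecular Claisen closures to 5–7‑membered 1,3‑diketones.

**Step 9**
Reactants: **14**; **11** (1.05 equiv)
Product: **15** (4S,6S,7S)‑7‑methyl‑7‑(4‑methylpent‑3‑enyl)‑2,4,6‑tris(3‑methylbut‑2‑enyl)cyclooctane‑1,3‑dione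
Conditions: K2CO3, acetone, 0 °C → rt
Reagents that add atoms: prenyl bromide (**11**), CC(C)=CCBr
Why: C‑alkylation of the doubly activated C6 of the 1,3‑dione gives the 2‑prenyl dione, whose C6 stereocentre is transient.

**Step 10**
Reactant: **15**
Product: **16** (2S,4S,6S,7S)‑2‑hydroxy‑7‑methyl‑7‑(4‑methylpent‑3‑enyl)‑2,4,6‑tris(3‑methylbut‑2‑enyl)cyclooctane‑1,3‑dione
Conditions: Cs2CO3, DMSO, O2 (1 atm), 25 °C; then P(OEt)3
Reagents that add atoms: dioxygen, O=O
Why: Autoxidation of the dione enolate gives the C6 hydroperoxide, which P(OEt)3 reduces to the tertiary alcohol, with O2 approaching the enolate face that the existing ring stereocentres leave open.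

**Step 11**
Reactants: **16**; **17** isobutyryl chloride
Product: **18** hyphenrone F, (2R,4R,5R,6S,8S)‑2‑hydroxy‑4‑(2‑methylpropanoyl)‑5‑methyl‑5‑(4‑methylpent‑3‑enyl)‑2,6,8‑tris(3‑methylbut‑2‑enyl)cyclooctane‑1,3‑dione
Conditions: LDA (3.3 equiv), THF, –78 → –20 °C; **17** (1.2 equiv); then K2CO3, MeOH
Reagents that add atoms: isobutyryl chloride (**17**), CC(C)C(=O)Cl
Why: C‑acylation of the C7 enolate at the only other acidic CH2 (C8) gives the β‑diketone, and any O‑acyl by‑products are cleaved by K2CO3/MeOH; C8 epimerizes to the thermodynamic configuration.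

## Compound list
1 | 6‑methylhept‑5‑en‑2‑one | CC(=O)CCC=C(C)C | starting material
2 | methyltriphenylphosphonium bromide | C[P+](c1ccccc1)(c1ccccc1)c1ccccc1.[Br-] | starting material
3 | 2,6‑dimethylhepta‑1,5‑diene | C=C(C)CCC=C(C)C | intermediate
4 | (R)‑but‑3‑en‑2‑ol | C=C[C@@H](C)O | starting material
5 | (2R,3E)‑4,8‑dimethylnona‑3,7‑dien‑2‑ol | C[C@@H](O)/C=C(/CCC=C(C)C)C | intermediate
6 | 5‑methylhex‑4‑enoic acid | CC(C)=CCCC(=O)O | starting material
7 | ester of 5 and 6 | C[C@@H](OC(=O)CCC=C(C)C)/C=C(/CCC=C(C)C)C | intermediate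
8 | Claisen acid | CC(C)=CCC[C@@](C)(/C=C/C)[C@H](CC=C(C)C)C(=O)O | intermediate
9 | methyl acrylate | C=CC(=O)OC | starting material
10 | Giese ester | COC(=O)CC[C@H](CC=C(C)C)[C@@](C)(CCC=C(C)C)/C=C/C | intermediate
11 | prenyl bromide | CC(C)=CCBr | starting material
12 | C4‑prenylated ester | COC(=O)C(CC=C(C)C)C[C@H](CC=C(C)C)[C@@](C)(CCC=C(C)C)/C=C/C | intermediate
13 | keto‑ester | COC(=O)C(CC=C(C)C)C[C@H](CC=C(C)C)[C@@](C)(CCC=C(C)C)CC(C)=O | intermediate
14 | cyclooctane‑1,3‑dione | CC(C)=CCC[C@]1(C)[C@@H](CC=C(C)C)C[C@H](CC=C(C)C)C(=O)CC(=O)C1 | intermediate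
15 | 2‑prenyl dione | CC(C)=CCC[C@]1(C)[C@@H](CC=C(C)C)C[C@H](CC=C(C)C)C(=O)C(CC=C(C)C)C(=O)C1 | intermediate
16 | 2‑hydroxy dione | CC(C)=CCC[C@]1(C)[C@@H](CC=C(C)C)C[C@H](CC=C(C)C)C(=O)[C@](O)(CC=C(C)C)C(=O)C1 | intermediate
17 | isobutyryl chloride | CC(C)C(=O)Cl | starting material
18 | hyphenrone F | CC(C)=CCC[C@]1(C)[C@@H](CC=C(C)C)C[C@H](CC=C(C)C)C(=O)[C@](O)(CC=C(C)C)C(=O)[C@H]1C(=O)C(C)C | target

## Totals
Total steps: 11. Longest linear sequence: 11.

## Three steps most likely to fail
1. **Step 8 (proposed new ring closure).** The C8 enolate could close the six‑membered ring instead, or the substrate could oligomerize. Fallback: protect the C7 ketone as its ketal and reduce the ester to the aldehyde (DIBAL). Then deprotect and close C5–C6 by Ti‑enolate intramolecular aldol, and oxidize the β‑hydroxy ketone with DMP to the 1,3‑dione.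
2. **Step 5 (photoredox Giese).** The C2 radical may cyclize 5‑exo onto the homoprenyl alkene, or C2 diastereoselectivity may be poor. Fallback: run step 4 as LDA, THF–DMPU (Z‑ketene acetal), which gives the required C2 configuration. Then reduce the acid (LiAlH4), convert the alcohol to the iodide (I2/PPh3/imidazole), and alkylate the lithium enolate of methyl 5‑methylhex‑4‑enoate to give **12** directly.
3. **Step 10 (C6 hydroxylation).** Autoxidation may give the wrong C6 epimer or trigger retro‑Claisen cleavage. Fallback: convert **15** to its C6 TBS enol ether (TBSOTf, Et3N), oxidize with DMDO (Rubottom), and remove the silyl group with TBAF.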